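Ring A is numbered C1 (OMe), C2 (prenyl), C3 (OH), C4 (H), C5 (E-styryl), C6 (prenyl). O3 is masked as a silyl ether, and the C6 prenyl group is cut between its CH2 and its CH=, leading back through ArCH2Cl and ArCH2OH to a C6 methyl ester.
Ring A is then opened at C4–C5 and C1–C6, with a CH2CH2 bridge restored across C1 and C4. This gives a 1-methoxy-3-silyloxycyclohexa-1,3-diene and methyl (E)-5-phenylpent-4-en-2-ynoate.
Enabling feature: C1, C2 and C3 carry OMe, prenyl and O in the same order as the vinylogous methyl ester of 2-prenylcyclohexane-1,3-dione. The carbon substituent on C6 sits beside the methoxy carbon and opposite C3–O, which is where a 1,3-dioxygenated diene directs the carbonyl-bearing carbon of an alkynoate.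
Forward: the dione is prenylated, O-methylated and silylated to the diene, and cinnamaldehyde is homologated to the ynoate. Cycloaddition with loss of ethylene then builds ring A, the only ring made (the phenyl ring is bought). The ester becomes the second prenyl group, and the phenol is freed last.
The target has no stereocentres. Its one stereoelement, the E styryl alkene, comes from trans-cinnamaldehyde and no later step touches it.
Key step: step 6

Remark on the chemistry: the prenylated dione is drawn as the diketone although it is largely enolised. The bicyclic cycloadduct is racemic and drawn as one enantiomer. 2-Methylprop-1-enylmagnesium bromide is taken as the commercial THF solution.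

Step 1
Reactants: 1 cyclohexane-1,3-dione; 2 prenyl bromide (1-bromo-3-methylbut-2-ene)
Product: 3 2-(3-methylbut-2-enyl)cyclohexane-1,3-dione
Conditions: KOH (1 equiv), H2O, 0 °C to rt
Reagents that add atoms: none
Why: SN2 C-alkylation of the stabilised 1,3-dione enolate with a soft allylic bromide; in water the enolate oxygens are hydrogen-bonded, which favours attack through C2, and the acidic product is separated from neutral O-alkylated material by base extraction.

Step 2
Reactants: 3 2-(3-methylbut-2-enyl)cyclohexane-1,3-dione
Product: 4 3-methoxy-2-(3-methylbut-2-enyl)cyclohex-2-en-1-one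
Conditions: Me2SO4 (1.1 equiv), K2CO3, acetone, reflux
Reagents that add atoms: dimethyl sulfate, COS(=O)(=O)OC
Why: O-alkylation of a vinylogous acid with a hard methylating agent gives the vinylogous ester (the dione is symmetric, so only one enol ether can form), and the basic medium avoids acid-induced cyclisation of the enol onto the prenyl double bond.

Step 3
Reactants: 4 3-methoxy-2-(3-methylbut-2-enyl)cyclohex-2-en-1-one
Product: 6 3-(tert-butyldimethylsilyloxy)-1-methoxy-2-(3-methylbut-2-enyl)cyclohexa-1,3-diene, via lithium dienolate 5 (not isolated)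
Conditions: LiN(i-Pr)2 (1.1 equiv), THF, −78 °C; TBSCl, DMPU, −78 °C to rt; cold NaHCO3 work-up
Reagents that add atoms: tert-butyldimethylsilyl chloride, CC(C)(C)[Si](C)(C)Cl
Why: Kinetic α′-deprotonation of a 3-alkoxyenone by a hindered amide base (the enolate of Stork–Danheiser chemistry) gives the cross-conjugated dienolate 5, and O-silylation traps it as the 1-methoxy-3-silyloxy-1,3-diene without touching the prenyl group.

Step 4
Reactants: 7 trans-cinnamaldehyde
Product: 8 [(1E)-4,4-dibromobuta-1,3-dien-1-yl]benzene
Conditions: CBr4 (2 equiv), PPh3 (4 equiv), CH2Cl2, 0 °C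
Reagents that add atoms: carbon tetrabromide, BrC(Br)(Br)Br
Why: First stage of the Corey–Fuchs reaction, in which the ylide Ph3P=CBr2 formed in the flask olefinates the aldehyde in a Wittig-type reaction and leaves the E alkene unchanged.

Step 5
Reactants: 8 [(1E)-4,4-dibromobuta-1,3-dien-1-yl]benzene
Product: 10 methyl (E)-5-phenylpent-4-en-2-ynoate, via lithium acetylide 9 (not isolated)
Conditions: n-BuLi (2.1 equiv), THF, −78 °C; ClCO2Me, −78 to 0 °C
Reagents that add atoms: methyl chloroformate, COC(=O)Cl
Why: Second stage of the Corey–Fuchs reaction, in which two equivalents of n-BuLi turn the 1,1-dibromoalkene into lithium acetylide 9 by bromine–lithium exchange and loss of LiBr, and C-acylation of 9 with the chloroformate gives the ynoate with the E alkene retained.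

Step 6
Reactants: 6 3-(tert-butyldimethylsilyloxy)-1-methoxy-2-(3-methylbut-2-enyl)cyclohexa-1,3-diene; 10 methyl (E)-5-phenylpent-4-en-2-ynoate
Product: 12 methyl 4-(tert-butyldimethylsilyloxy)-2-methoxy-3-(3-methylbut-2-enyl)-6-[(E)-2-phenylethenyl]benzoate, via bicyclo[2.2.2]octadiene adduct 11 (not isolated)
Conditions: 6 (1.5 equiv), BHT (5 mol %), mesitylene, pressure tube, 110 °C then 165 °C
Reagents that add atoms: none
Why: The donor-substituted diene C1=C2–C3=C4 of 6 and the ester-activated triple bond of 10 combine in a concerted but asynchronous normal-electron-demand [4+2] cycloaddition that forms C4–C5 and C1–C6 and gives adduct 11, whose saturated CH2–CH2 bridge then leaves as ethylene in a retro-Diels–Alder step driven by aromatisation. This is the Alder–Rickert reaction, established for 1-methoxy-3-silyloxycyclohexa-1,3-dienes (2-alkyl members included) with propiolates, 2-alkynoates and acetylenedicarboxylates. Ring A closes intermolecularly by suprafacial union of a four-carbon and a two-carbon unit, first as one six-membered ring of the bicycle and then as the benzene ring once the bridge has gone. The two bridgehead stereocentres of 11 are fixed only relative to each other by the bicyclic frame, 11 is racemic and both centres vanish on aromatisation, so no stereocontrol is required and the E alkene is a spectator. The step needs regioselectivity, and the C1 methoxy and C3 silyloxy donors secure it because both raise the HOMO coefficient at the unsubstituted terminus C4, which therefore bonds to the electrophilic β-carbon of the ynoate and places styryl at C5 and the ester at C6 next to OMe. Chemoselectivity for the triple bond over the styryl double bond follows from the direct conjugation of the alkyne with the ester and from the styrene conjugation that attack at the alkene would sacrifice.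

Step 7
Reactants: 12 methyl 4-(tert-butyldimethylsilyloxy)-2-methoxy-3-(3-methylbut-2-enyl)-6-[(E)-2-phenylethenyl]benzoate
Product: 13 {4-(tert-butyldimethylsilyloxy)-2-methoxy-3-(3-methylbut-2-enyl)-6-[(E)-2-phenylethenyl]phenyl}methanol
Conditions: i-Bu2AlH (3 equiv), CH2Cl2, −78 to 0 °C; aq. potassium sodium tartrate
Reagents that add atoms: none
Why: Aluminium hydride reduction of an ester passes the aldehyde stage and stops at the benzylic alcohol even for 2,6-disubstituted benzoates, while the aryl silyl ether and the three C=C bonds are inert at or below 0 °C.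

Step 8
Reactants: 13 {4-(tert-butyldimethylsilyloxy)-2-methoxy-3-(3-methylbut-2-enyl)-6-[(E)-2-phenylethenyl]phenyl}methanol
Product: 15 tert-butyl{4-(chloromethyl)-3-methoxy-2-(3-methylbut-2-enyl)-5-[(E)-2-phenylethenyl]phenoxy}dimethylsilane, via benzylic mesylate 14 (not isolated)
Conditions: MsCl, Et3N, LiCl (3 equiv), THF, 0 °C to rt; used crude at once
Reagents that add atoms: lithium chloride, [Li+].[Cl-] (chloride of 15); methanesulfonyl chloride, CS(=O)(=O)Cl (mesyl group of 14)
Why: Mesylation followed by SN2 displacement with chloride in the same flask, the method used for sensitive allylic and benzylic alcohols, keeps the medium basic so that neither the prenyl alkene nor the silyl ether meets HCl.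

Step 9
Reactants: 15 tert-butyl{4-(chloromethyl)-3-methoxy-2-(3-methylbut-2-enyl)-5-[(E)-2-phenylethenyl]phenoxy}dimethylsilane; 16 2-methylprop-1-enylmagnesium bromide
Product: 17 tert-butyl{3-methoxy-2,4-bis(3-methylbut-2-enyl)-5-[(E)-2-phenylethenyl]phenoxy}dimethylsilane
Conditions: 16 (2 equiv), CuI (10 mol %), THF, −30 °C to rt
Reagents that add atoms: none
Why: Copper-catalysed Kumada-type sp3–sp2 cross-coupling, in which the alkenyl cuprate formed from 16 and CuI displaces the benzylic chloride, is a standard way to turn ArCH2X into a prenyl arene, and the aryl silyl ether is inert to the Grignard reagent.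

Step 10
Reactants: 17 tert-butyl{3-methoxy-2,4-bis(3-methylbut-2-enyl)-5-[(E)-2-phenylethenyl]phenoxy}dimethylsilane
Product: 18 chiricanine C, 3-methoxy-2,4-bis(3-methylbut-2-enyl)-5-[(E)-2-phenylethenyl]phenol
Conditions: Bu4NF (1.1 equiv), AcOH (1.1 equiv), THF, 0 °C
Reagents that add atoms: none
Why: Fluoride-induced cleavage of the aryl silyl ether is driven by the strong Si–F bond, and acetic acid protonates the phenoxide so that the electron-rich prenylated stilbenol is released under near-neutral conditions.

Compound list
1 | cyclohexane-1,3-dione | O=C1CCCC(=O)C1 | starting material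
2 | prenyl bromide (1-bromo-3-methylbut-2-ene) | CC(C)=CCBr | starting material
3 | 2-(3-methylbut-2-enyl)cyclohexane-1,3-dione | O=C1CCCC(=O)C1CC=C(C)C | intermediate
4 | 3-methoxy-2-(3-methylbut-2-enyl)cyclohex-2-en-1-one | COC1=C(CC=C(C)C)C(=O)CCC1 | intermediate
5 | lithium 5-methoxy-6-(3-methylbut-2-enyl)cyclohexa-1,5-dien-1-olate | [Li]OC1=CCCC(OC)=C1CC=C(C)C | intermediate
6 | 3-(tert-butyldimethylsilyloxy)-1-methoxy-2-(3-methylbut-2-enyl)cyclohexa-1,3-diene, also named tert-butyl{[5-methoxy-6-(3-methylbut-2-enyl)cyclohexa-1,5-dien-1-yl]oxy}dimethylsilane | COC1=C(CC=C(C)C)C(O[Si](C)(C)C(C)(C)C)=CCC1 | intermediate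
7 | trans-cinnamaldehyde | O=C/C=C/c1ccccc1 | starting material
8 | [(1E)-4,4-dibromobuta-1,3-dien-1-yl]benzene | BrC(Br)=C/C=C/c1ccccc1 | intermediate
9 | lithium (E)-4-phenylbut-3-en-1-yn-1-ide | [Li]C#C/C=C/c1ccccc1 | intermediate
10 | methyl (E)-5-phenylpent-4-en-2-ynoate | COC(=O)C#C/C=C/c1ccccc1 | intermediate
11 | methyl 5-(tert-butyldimethylsilyloxy)-1-methoxy-6-(3-methylbut-2-enyl)-3-[(E)-2-phenylethenyl]bicyclo[2.2.2]octa-2,5-diene-2-carboxylate (racemic, one enantiomer drawn) | CO[C@@]12CC[C@@H](C(O[Si](C)(C)C(C)(C)C)=C1CC=C(C)C)C(/C=C/c3ccccc3)=C2C(=O)OC | intermediate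
12 | methyl 4-(tert-butyldimethylsilyloxy)-2-methoxy-3-(3-methylbut-2-enyl)-6-[(E)-2-phenylethenyl]benzoate | COC(=O)c1c(OC)c(CC=C(C)C)c(O[Si](C)(C)C(C)(C)C)cc1/C=C/c1ccccc1 | intermediate
13 | {4-(tert-butyldimethylsilyloxy)-2-methoxy-3-(3-methylbut-2-enyl)-6-[(E)-2-phenylethenyl]phenyl}methanol | OCc1c(OC)c(CC=C(C)C)c(O[Si](C)(C)C(C)(C)C)cc1/C=C/c1ccccc1 | intermediate
14 | {4-(tert-butyldimethylsilyloxy)-2-methoxy-3-(3-methylbut-2-enyl)-6-[(E)-2-phenylethenyl]phenyl}methyl methanesulfonate | CS(=O)(=O)OCc1c(OC)c(CC=C(C)C)c(O[Si](C)(C)C(C)(C)C)cc1/C=C/c1ccccc1 | intermediate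
15 | tert-butyl{4-(chloromethyl)-3-methoxy-2-(3-methylbut-2-enyl)-5-[(E)-2-phenylethenyl]phenoxy}dimethylsilane | ClCc1c(OC)c(CC=C(C)C)c(O[Si](C)(C)C(C)(C)C)cc1/C=C/c1ccccc1 | intermediate
16 | 2-methylprop-1-enylmagnesium bromide | CC(C)=C[Mg]Br | starting material
17 | tert-butyl{3-methoxy-2,4-bis(3-methylbut-2-enyl)-5-[(E)-2-phenylethenyl]phenoxy}dimethylsilane | COc1c(CC=C(C)C)c(O[Si](C)(C)C(C)(C)C)cc(/C=C/c2ccccc2)c1CC=C(C)C | intermediate
18 | chiricanine C | COc1c(CC=C(C)C)c(O)cc(/C=C/c2ccccc2)c1CC=C(C)C | target

Total step count: 10. Longest linear sequence: 8 (steps 1, 2, 3, 6, 7, 8, 9, 10).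

Steps most likely to fail

Step 6. A tetrasubstituted diene and a β-substituted ynoate may cycloadd more slowly than the diene undergoes [1,5]-hydrogen shifts and the conjugated enyne oligomerises at the temperature required. The fallback sets out from 6 and attaches the styryl group only after ring A exists. Methyl propiolate is brominated (NBS, AgNO3 cat., acetone, rt) to methyl 3-bromopropiolate F1, a smaller and more electrophilic alkyne with no heat-sensitive enyne. With the same donor-controlled orientation it should add to 6 at lower temperature to give the bromo bicyclo[2.2.2]octadiene adduct F2. On further heating this loses ethylene to give methyl 6-bromo-4-(tert-butyldimethylsilyloxy)-2-methoxy-3-(3-methylbut-2-enyl)benzoate F3. A Mizoroki–Heck reaction with styrene (Pd(OAc)2, P(o-tol)3, Et3N, MeCN, 90 °C) should then give the E alkene selectively and leave the trisubstituted prenyl alkene alone. The sequence returns to the route at 12.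

Step 9. Wurtz-type homocoupling and halogen–metal exchange of the hindered, electron-rich benzylic chloride may outrun the cross-coupling. The fallback sets out from 15 and reverses the polarity of the coupling. Insertion of Zn dust in the presence of LiCl (THF, 25 °C) gives the benzylic zinc chloride F4, which cannot ionise. Negishi coupling with commercial 1-bromo-2-methylprop-1-ene (Pd(OAc)2, SPhos, THF, 25 to 50 °C, zerovalent palladium formed in the flask) then returns to the route at 17.

Step 8. The ortho methoxy and para silyloxy groups assist ionisation of the chloromethyl group. This may cause self-alkylation, hydrolysis or cyclisation onto the neighbouring styryl double bond during formation and handling. The fallback sets out from 13 and never makes a benzylic halide. Phosphorylation ((EtO)2P(O)Cl, Et3N, DMAP cat., CH2Cl2, 0 °C) gives the benzylic diethyl phosphate F5, an isolable and much less ionisable electrophile. Its copper-catalysed coupling with 16 (CuBr·SMe2 10 mol %, P(OEt)3 20 mol %, THF, 0 to 40 °C) belongs to a class known for benzylic phosphates and organomagnesium reagents. This bypasses 14 and 15 and returns to the route at 17.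

Further compounds
F1 | step 6 | methyl 3-bromopropiolate | COC(=O)C#CBr
F2 | step 6 | methyl 3-bromo-5-(tert-butyldimethylsilyloxy)-1-methoxy-6-(3-methylbut-2-enyl)bicyclo[2.2.2]octa-2,5-diene-2-carboxylate (racemic, one enantiomer drawn) | CO[C@@]12CC[C@@H](C(O[Si](C)(C)C(C)(C)C)=C1CC=C(C)C)C(Br)=C2C(=O)OC
F3 | step 6 | methyl 6-bromo-4-(tert-butyldimethylsilyloxy)-2-methoxy-3-(3-methylbut-2-enyl)benzoate | COC(=O)c1c(OC)c(CC=C(C)C)c(O[Si](C)(C)C(C)(C)C)cc1Br
F4 | step 9 | {4-(tert-butyldimethylsilyloxy)-2-methoxy-3-(3-methylbut-2-enyl)-6-[(E)-2-phenylethenyl]benzyl}zinc chloride | Cl[Zn]Cc1c(OC)c(CC=C(C)C)c(O[Si](C)(C)C(C)(C)C)cc1/C=C/c1ccccc1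
F5 | step 8 | {4-(tert-butyldimethylsilyloxy)-2-methoxy-3-(3-methylbut-2-enyl)-6-[(E)-2-phenylethenyl]phenyl}methyl diethyl phosphate | CCOP(=O)(OCC)OCc1c(OC)c(CC=C(C)C)c(O[Si](C)(C)C(C)(C)C)cc1/C=C/c1ccccc1
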